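**Strategy**

The trans-fused oxepane–cyclohexane is cut at two bonds: the ring-fusion bond between the methyl-bearing quaternary carbon (C6) and the ether CH (C7), and the ether bond from the ring oxygen to CMe2 (C2). One flask operation on acyclic diol 13 makes both: oxidation unmasks an aldehyde that a tetrasubstituted (Z)-allylboronate captures through a closed transition state (cyclohexane ring, C6 and C7 set); the new C7 oxygen then opens the (S)-2,2-dimethyloxirane at its tertiary carbon, closing the oxepane. The step exploits the 1,5-relationship of C7–O and C2 along C6–C5–C4–C3–C2. The resulting left iodide is joined to a carvone-derived cis-octalone by 1,2-addition and oxidative enone transposition.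

Key step: step 9

Atom labels used below. Left half: C2 (CMe2), C3 (CHOH), C4, C5, C6 (quaternary C–Me), C7 (CH–O), C8, C9, C10 (C(Me)OH), C11 (CH carrying the chain), C12, C13 (linker). Right half: C1′ (enone carbon carrying the chain), C2′ (C–Me), C3′ (C=O), C4′, C4a′, C5′ (C(Me)OH), C6′, C7′, C8′ (CMe2), C8a′; ring 1 is the enone ring, ring 2 the carbocycle with the gem-dimethyl group.

Remark (assumption): the L-fructose-derived Shi ketone is taken to give the (S)-2,2-dimethyl-3-alkyloxirane, the mirror image of the outcome with the usual D-fructose-derived catalyst.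

Remark (assumption): 4-chloro-4-methylpent-1-ene is made in step 12 because only the corresponding alcohol is assumed to be stocked.

**Left half**

Step 1
Reactants: 1 geraniol
Product: 2 (2S,3S)-2,3-epoxygeraniol
Conditions: Ti(OiPr)4 (cat.), L-(+)-diisopropyl tartrate, t-BuOOH, 4 Å MS, CH2Cl2, −20 °C
Reagents that add atoms: tert-butyl hydroperoxide, CC(C)(C)OO
Why: Sharpless asymmetric epoxidation; the L-(+)-tartrate complex delivers oxygen to the face that gives the (2S,3S)-epoxide, which fixes the future C10 carbinol centre.

Step 2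
Reactants: 2 (2S,3S)-2,3-epoxygeraniol
Product: 3 (2R,3S)-1-chloro-2,3-epoxy-3,7-dimethyloct-6-ene
Conditions: PPh3, CCl4, NaHCO3, reflux
Reagents that add atoms: carbon tetrachloride, ClC(Cl)(Cl)Cl
Why: Appel chlorination of the primary alcohol leaves the epoxide and both stereocentres untouched.

Step 3
Reactants: 3 (2R,3S)-1-chloro-2,3-epoxy-3,7-dimethyloct-6-ene
Product: 4 (S)-3,7-dimethyloct-6-en-1-yn-3-ol
Conditions: n-BuLi (3.3 equiv), THF, −35 °C; aq. NH4Cl
Reagents that add atoms: none
Why: base-induced double elimination of a 2,3-epoxy chloride (epoxide opening to the chloroallyl alkoxide, then dehydrochlorination) should give the tertiary propargylic alcohol with the tertiary C–O bond unbroken, so the (S) centre is retained.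

Step 4
Reactants: 4 (S)-3,7-dimethyloct-6-en-1-yn-3-ol
Product: 6 (S)-4-methylhex-5-yne-1,4-diol, via hydroxy aldehyde 5 (not isolated)
Conditions: O3, CH2Cl2/MeOH, −78 °C; then NaBH4, −78 → 23 °C
Reagents that add atoms: ozone, [O-][O+]=O
Why: ozonolysis with reductive work-up; the electron-rich trisubstituted alkene should react far faster than the terminal alkyne.

Step 5
Reactants: 6 (S)-4-methylhex-5-yne-1,4-diol; 7 5-bromo-2-methylpent-2-ene
Product: 8 (S)-4,10-dimethylundec-9-en-5-yne-1,4-diol
Conditions: n-BuLi (3.1 equiv), THF/DMPU, −78 → 23 °C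
Reagents that add atoms: none
Why: SN2 alkylation of the lithium acetylide; the two lithium alkoxides are much poorer nucleophiles and should stay unalkylated.

Step 6
Reactants: 8 (S)-4,10-dimethylundec-9-en-5-yne-1,4-diol
Product: 10 (4S,5E)-5-iodo-4,6,10-trimethylundeca-5,9-diene-1,4-diol, via alkenylmagnesium species 9 (not isolated)
Conditions: Fe(acac)3 (15 mol %), MeMgBr (5 equiv), THF, −20 → 0 °C; then I2, −78 → 0 °C
Reagents that add atoms: methylmagnesium bromide, C[Mg]Br; iodine, II
Why: alkoxide-directed iron-catalysed syn-carbomagnesiation of the propargylic alcohol should place methyl on the distal carbon C6 and magnesium on C11, and iodinolysis with retention gives the iodoalkene with Me cis to I and the C5 chain cis to C10.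

Step 7
Reactants: 10 (4S,5E)-5-iodo-4,6,10-trimethylundeca-5,9-diene-1,4-diol
Product: 11 (4S,5E)-8-[(2S)-3,3-dimethyloxiran-2-yl]-5-iodo-4,6-dimethyloct-5-ene-1,4-diol
Conditions: L-fructose-derived Shi ketone (30 mol %), Oxone, K2CO3, Bu4NHSO4, MeCN/dimethoxymethane/aq. Na2B4O7 buffer, 0 °C
Reagents that add atoms: potassium peroxymonosulfate, [K+].[O-]S(=O)(=O)OO
Why: Shi asymmetric epoxidation; the chiral dioxirane should epoxidise the unhindered trisubstituted alkene through the spiro transition state to the (S)-epoxide, while the hindered, iodine-deactivated tetrasubstituted alkene is left alone.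

Step 8
Reactants: 11 (4S,5E)-8-[(2S)-3,3-dimethyloxiran-2-yl]-5-iodo-4,6-dimethyloct-5-ene-1,4-diol
Product: 13 (4S,5Z)-8-[(2S)-3,3-dimethyloxiran-2-yl]-4,6-dimethyl-5-[(4,4,5,5-tetramethyl-1,3,2-dioxaborolan-2-yl)methyl]oct-5-ene-1,4-diol, via trilithio intermediate 12 (not isolated)
Conditions: MeLi (2.1 equiv), THF, −78 °C; t-BuLi (2.1 equiv), −78 °C; ICH2Bpin, −78 → 23 °C; aq. NH4Cl
Reagents that add atoms: 2-(iodomethyl)-4,4,5,5-tetramethyl-1,3,2-dioxaborolane, ICB1OC(C)(C)C(C)(C)O1
Why: iodine–lithium exchange with retention of alkene geometry, then Matteson-type homologation (borate formation and 1,2-shift of the alkenyl group with loss of iodide) should give the allylic pinacol boronate.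

Step 9
Reactants: 13 (4S,5Z)-8-[(2S)-3,3-dimethyloxiran-2-yl]-4,6-dimethyl-5-[(4,4,5,5-tetramethyl-1,3,2-dioxaborolan-2-yl)methyl]oct-5-ene-1,4-diol
Product: 16 trans-fused 2,2,5a,7-tetramethyl-6-methylidene-decahydro-1-benzoxepine-3,7-diyl bis(triethylsilyl) ether (C3, C6, C7, C10 as in the target), via aldehyde 14 (not isolated), via borate 15 (not isolated)
Conditions: Dess–Martin periodinane (1.1 equiv), CH2Cl2, 0 → 40 °C; then 2,6-lutidine, Et3SiOTf, CH2Cl2/MeNO2, −40 → 0 °C
Reagents that add atoms: triethylsilyl trifluoromethanesulfonate, CC[Si](CC)(CC)OS(=O)(=O)C(F)(F)F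
Why: Oxidation of the primary alcohol gives aldehyde 14, which the neutral boronate captures intramolecularly (closest known type: thermal allylboration of aldehydes by γ,γ-disubstituted pinacol allylboronates) to give borate 15, and the silyl triflate then triggers opening of the epoxide by the C7 oxygen (closest known type: silyl-triflate-promoted hydroxy-epoxide oxacyclisation). The cyclohexane closes through C6–C7 in a closed six-membered chair-like transition state (boron bridging the aldehyde oxygen and C12) with both alkene carbons ending in the ring, and the oxepane closes 7-endo-tet at the tertiary epoxide carbon C2. C6 and C7 are set relative to each other by the (Z)-alkene geometry: the C5 chain, cis to C10, becomes axial and trans to the axial C7–O, so that after ring flip C7–O and C5 are trans-diequatorial and C6–Me is axial. Both are set relative to C10 by the chair that places the small C10–OH axial and C10–Me equatorial, and C3 keeps the epoxide configuration because the oxygen attacks C2. The step needs chemoselectivity (the aldehyde must be consumed before any acid meets the epoxide, secured by the neutral boronate and by adding the silyl triflate only afterwards) and regioselectivity (7-endo over 6-exo, secured by SN1-like opening at the tertiary carbon under silyl activation). Excess silyl triflate also silylates C10–OH, so the product should emerge protected for the following steps.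

Step 10
Reactants: 16 bicyclic bis(triethylsilyl) ether with exocyclic methylene
Product: 18 2-[(C11-H axial) bis(triethylsilyloxy)-2,2,5a,7-tetramethyl-decahydro-1-benzoxepin-6-yl]ethanol, via aldehyde 17 (not isolated)
Conditions: Rh(acac)(CO)2 (2 mol %), tris(2,4-di-tert-butylphenyl) phosphite, CO/H2 (1:1, 40 bar), toluene, 90 °C; then NaBH4, MeOH, 0 °C
Reagents that add atoms: carbon monoxide, [C-]#[O+]
Why: rhodium-catalysed hydroformylation of the 1,1-disubstituted alkene must be anti-Markovnikov, hydrogen should reach C11 from the face opposite the two axial methyl groups on C6 and C10 (C11–H axial, chain equatorial), and borohydride then reduces the aldehyde.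

Step 11
Reactants: 18 primary alcohol
Product: 19 the corresponding primary iodide (C13–I)
Conditions: I2, PPh3, imidazole, CH2Cl2, 0 → 23 °C
Reagents that add atoms: iodine, II
Why: Appel-type iodination of the only free (primary) alcohol.

**Right half**

Step 12
Reactants: 20 2-methylpent-4-en-2-ol
Product: 21 4-chloro-4-methylpent-1-ene
Conditions: conc. HCl, 0 → 23 °C
Reagents that add atoms: hydrogen chloride, Cl
Why: SN1 substitution of the tertiary alcohol; the monosubstituted alkene should not add HCl under these conditions.

Step 13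
Reactants: 22 (S)-(+)-carvone
Product: 23 (S)-carvone trimethylsilyl dienol ether (2-silyloxy-1,3-diene)
Conditions: LDA, THF, −78 °C; Me3SiCl
Reagents that add atoms: chlorotrimethylsilane, C[Si](C)(C)Cl
Why: kinetic α′-deprotonation of the enone and O-silylation give the cross-conjugated silyl dienol ether; the carvone stereocentre (future C4a′) is untouched.

Step 14
Reactants: 23 (S)-carvone trimethylsilyl dienol ether; 21 4-chloro-4-methylpent-1-ene
Product: 24 (5S)-2-methyl-6-(2-methylpent-4-en-2-yl)-5-(prop-1-en-2-yl)cyclohex-2-en-1-one, 5,6-trans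
Conditions: TiCl4, CH2Cl2, −45 °C
Reagents that add atoms: none
Why: Lewis-acid-mediated α-tert-alkylation of a silyl enol ether (SN1, Mukaiyama type); the tertiary cation should attack C8a′ anti to the isopropenyl group, giving the trans isomer and the quaternary C8′.

Step 15
Reactants: 24 5,6-trans enone
Product: 26 (5S)-2-methyl-6-(2-methylpent-4-en-2-yl)-5-(prop-1-en-2-yl)cyclohex-2-en-1-one, 5,6-cis, via lithium enolate 25 (not isolated)
Conditions: LDA, THF, −78 °C; then AcOH in THF, −78 °C
Reagents that add atoms: none
Why: kinetic α′-deprotonation followed by kinetic protonation; A(1,2) strain with the tert-alkyl group on the enolate carbon should force the isopropenyl group pseudo-axial, so the proton arrives anti to it and C8a′–H ends cis to C4a′–H.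

Step 16
Reactants: 26 5,6-cis enone
Product: 27 cis-2,5,8,8-tetramethyl-4,4a,7,8-tetrahydronaphthalen-1(8aH)-one (4aS, ring-fusion hydrogens cis)
Conditions: second-generation Grubbs catalyst (H2IMes)(PCy3)Cl2Ru=CHPh (5 mol %), CH2Cl2, 40 °C
Reagents that add atoms: none
Why: ring-closing metathesis of the terminal alkene with the isopropenyl group closes ring 2 as a trisubstituted cyclohexene under neutral conditions that should not epimerise C8a′.

**Union and end game**

Step 17
Reactants: 19 primary iodide; 27 cis-fused dienone
Product: 29 tertiary allylic alcohol (C1′ carbinol, configuration at C1′ not controlled), via alkyllithium 28 (not isolated)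
Conditions: t-BuLi (2.1 equiv), Et2O/pentane, −78 °C; CeCl3, THF, −78 °C; then 27, −78 → 0 °C
Reagents that add atoms: none
Why: iodine–lithium exchange and 1,2-addition of the organocerium reagent to the enone carbonyl; its low basicity should suppress enolisation at C8a′, and the new carbinol centre is removed in the next step.

Step 18
Reactants: 29 tertiary allylic alcohol
Product: 30 bis(triethylsilyl) ether of the 3-alkyl-2-methylcyclohexenone (C5′=C6′ alkene still present)
Conditions: pyridinium chlorochromate, NaOAc, 4 Å MS, CH2Cl2, 23 °C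
Reagents that add atoms: pyridinium chlorochromate, [O-][Cr](=O)(=O)Cl.c1cc[nH+]cc1
Why: Babler–Dauben oxidative 1,3-transposition; the chromate ester of the tertiary allylic alcohol undergoes [3,3]-shift and oxidation to the transposed enone without touching C4a′ or C8a′.

Step 19
Reactants: 30 bis(triethylsilyl) ether
Product: 31 3,10-diol with the C5′=C6′ alkene
Conditions: HF·pyridine, pyridine, THF, 0 → 23 °C
Reagents that add atoms: none
Why: fluoride-mediated cleavage of both triethylsilyl ethers under buffered conditions that should leave the enone and the alkene alone.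

Step 20
Reactants: 31 3,10-diol with the C5′=C6′ alkene
Product: 32 target
Conditions: Co(acac)2 (20 mol %), PhSiH3, O2 (1 atm), THF/i-PrOH, 23 °C; aq. Na2S2O3
Reagents that add atoms: dioxygen, O=O
Why: Mukaiyama hydration (hydrogen-atom transfer, Markovnikov); the tertiary C5′ radical should be trapped by oxygen anti to C4′, that is on the convex face syn to the ring-fusion hydrogens, and the tetrasubstituted enone should be too hindered to accept a hydrogen atom.

**Compound list**

1 | geraniol | CC(C)=CCC/C(C)=C/CO | starting material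
2 | (2S,3S)-2,3-epoxygeraniol | OC[C@@H]1O[C@@]1(C)CCC=C(C)C | intermediate
3 | (2R,3S)-1-chloro-2,3-epoxy-3,7-dimethyloct-6-ene | ClC[C@@H]1O[C@@]1(C)CCC=C(C)C | intermediate
4 | (S)-3,7-dimethyloct-6-en-1-yn-3-ol | C#C[C@@](C)(O)CCC=C(C)C | intermediate
5 | (S)-4-hydroxy-4-methylhex-5-ynal (in equilibrium with its lactol) | C#C[C@@](C)(O)CCC=O | intermediate
6 | (S)-4-methylhex-5-yne-1,4-diol | C#C[C@@](C)(O)CCCO | intermediate
7 | 5-bromo-2-methylpent-2-ene | BrCCC=C(C)C | starting material
8 | (S)-4,10-dimethylundec-9-en-5-yne-1,4-diol | OCCC[C@](C)(O)C#CCCC=C(C)C | intermediate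
9 | alkenylmagnesium bromide bis(bromomagnesium alkoxide) from syn-carbomagnesiation | Br[Mg]OCCC[C@](C)(O[Mg]Br)/C([Mg]Br)=C(/C)CCC=C(C)C | intermediate
10 | (4S,5E)-5-iodo-4,6,10-trimethylundeca-5,9-diene-1,4-diol | OCCC[C@](C)(O)/C(I)=C(/C)CCC=C(C)C | intermediate
11 | (4S,5E)-8-[(2S)-3,3-dimethyloxiran-2-yl]-5-iodo-4,6-dimethyloct-5-ene-1,4-diol | OCCC[C@](C)(O)/C(I)=C(/C)CC[C@@H]1OC1(C)C | intermediate
12 | alkenyllithium dilithium alkoxide from 11 | [Li]OCCC[C@](C)(O[Li])/C([Li])=C(/C)CC[C@@H]1OC1(C)C | intermediate
13 | (4S,5Z)-allylic pinacol boronate diol with (S)-epoxide | OCCC[C@](C)(O)/C(CB1OC(C)(C)C(C)(C)O1)=C(/C)CC[C@@H]2OC2(C)C | intermediate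
14 | aldehyde from 13 (largely as lactol) | O=CCC[C@](C)(O)/C(CB1OC(C)(C)C(C)(C)O1)=C(/C)CC[C@@H]2OC2(C)C | intermediate
15 | cyclohexyl pinacol borate from allylboration (exocyclic methylene, C6 and C7 set) | C=C1[C@](C)(CC[C@@H]2OC2(C)C)[C@@H](OB3OC(C)(C)C(C)(C)O3)CC[C@]1(C)O | intermediate
16 | trans-fused 2,2,5a,7-tetramethyl-6-methylidene-decahydro-1-benzoxepine-3,7-diyl bis(triethylsilyl) ether | C=C1[C@]2(C)CC[C@H](O[Si](CC)(CC)CC)C(C)(C)O[C@H]2CC[C@]1(C)O[Si](CC)(CC)CC | intermediate
17 | C13 aldehyde from hydroformylation of 16 | O=CC[C@H]1[C@]2(C)CC[C@H](O[Si](CC)(CC)CC)C(C)(C)O[C@H]2CC[C@]1(C)O[Si](CC)(CC)CC | intermediate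
18 | C13 primary alcohol | OCC[C@H]1[C@]2(C)CC[C@H](O[Si](CC)(CC)CC)C(C)(C)O[C@H]2CC[C@]1(C)O[Si](CC)(CC)CC | intermediate
19 | C13 primary iodide | ICC[C@H]1[C@]2(C)CC[C@H](O[Si](CC)(CC)CC)C(C)(C)O[C@H]2CC[C@]1(C)O[Si](CC)(CC)CC | intermediate
20 | 2-methylpent-4-en-2-ol | CC(C)(O)CC=C | starting material
21 | 4-chloro-4-methylpent-1-ene | CC(C)(Cl)CC=C | intermediate
22 | (S)-(+)-carvone | CC1=CC[C@@H](CC1=O)C(C)=C | starting material
23 | (S)-carvone trimethylsilyl dienol ether | CC1=CC[C@@H](C=C1O[Si](C)(C)C)C(C)=C | intermediate
24 | (5S)-2-methyl-6-(2-methylpent-4-en-2-yl)-5-(prop-1-en-2-yl)cyclohex-2-en-1-one, 5,6-trans | CC1=CC[C@H](C(C)=C)[C@H](C1=O)C(C)(C)CC=C | intermediate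
25 | lithium enolate of 24 | CC1=CC[C@H](C(C)=C)C(C(C)(C)CC=C)=C1O[Li] | intermediate
26 | (5S)-2-methyl-6-(2-methylpent-4-en-2-yl)-5-(prop-1-en-2-yl)cyclohex-2-en-1-one, 5,6-cis | CC1=CC[C@H](C(C)=C)[C@@H](C1=O)C(C)(C)CC=C | intermediate
27 | cis-2,5,8,8-tetramethyl-4,4a,7,8-tetrahydronaphthalen-1(8aH)-one (4aS) | CC1=CC[C@H]2[C@@H](C1=O)C(C)(C)CC=C2C | intermediate
28 | alkyllithium from 19 | [Li]CC[C@H]1[C@]2(C)CC[C@H](O[Si](CC)(CC)CC)C(C)(C)O[C@H]2CC[C@]1(C)O[Si](CC)(CC)CC | intermediate
29 | tertiary allylic alcohol from addition of 28 to 27 (C1′ configuration undefined) | CC1=CC[C@H]2[C@@H](C1(O)CC[C@H]3[C@]4(C)CC[C@H](O[Si](CC)(CC)CC)C(C)(C)O[C@H]4CC[C@]3(C)O[Si](CC)(CC)CC)C(C)(C)CC=C2C | intermediate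
30 | transposed enone, bis(triethylsilyl) ether, C5′=C6′ alkene | CC1=C(CC[C@H]3[C@]4(C)CC[C@H](O[Si](CC)(CC)CC)C(C)(C)O[C@H]4CC[C@]3(C)O[Si](CC)(CC)CC)[C@@H]2[C@H](CC1=O)C(C)=CCC2(C)C | intermediate
31 | transposed enone, free 3,10-diol, C5′=C6′ alkene | CC1=C(CC[C@H]3[C@]4(C)CC[C@H](O)C(C)(C)O[C@H]4CC[C@]3(C)O)[C@@H]2[C@H](CC1=O)C(C)=CCC2(C)C | intermediate
32 | target | CC1=C(CC[C@H]2[C@]3(C)CC[C@H](O)C(C)(C)O[C@H]3CC[C@]2(C)O)[C@@H]2[C@H](CC1=O)[C@@](C)(O)CCC2(C)C | target

**Count and risks**

Total step count: 20. Longest linear sequence: 15 steps (steps 1–11, then 17–20).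

Steps most likely to fail:

1. Step 9. The hindered pinacol boronate may add too slowly through the bridged closed transition state, so that the lactol form of the γ-hydroxy aldehyde is over-oxidised, and oxidant by-products are carried into the silyl triflate stage, where opening at the secondary epoxide carbon (6-exo) can also compete. Fallback, setting out from 13 and coming back at 16: 13 is converted with KHF2 into the potassium allyltrifluoroborate F1. F1 is oxidised under Parikh–Doering conditions to the aldehyde trifluoroborate F2, which should be stable because a trifluoroborate does not add without activation. Allylation is then triggered on its own under phase-transfer conditions (Bu4NI, CH2Cl2/H2O) through the same closed transition state, and the diol epoxide F3 is isolated and purified. F3 is then cyclised and silylated with Et3SiOTf/2,6-lutidine in a clean medium to give 16.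

2. Step 10. Hydroformylation at an alkene flanked by two quaternary carbons may stall, hydrogenate the alkene, or deliver hydrogen to C11 from the wrong face. Fallback, setting out from 16 and coming back at 18: hydroboration with the small reagent BH3·SMe2 from the face opposite the axial methyl groups, then pinacol, gives the primary boronate F4. Matteson homologation (BrCH2Cl, n-BuLi, −78 °C) gives the one-carbon-extended boronate F5. Oxidation with NaBO3 gives 18.

3. Step 15. LDA may deprotonate at C4′ (γ) instead of the hindered C8a′–H, giving the linear dienolate and a deconjugated enone, or the protonation may show poor facial selectivity. Fallback, setting out from 24 and coming back at 27: the trans isomer 24 is ring-closed first (second-generation Grubbs catalyst) to the trans-fused dienone F6. C8a′ is then epimerised on the bicycle under equilibrating conditions (DBU, toluene). The cis-fused 27 is expected to be favoured there because it relieves the peri interaction between the C1′ carbonyl and the gem-dimethyl group, but this is not certain.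

Further compounds
F1 | step 9 | potassium allyltrifluoroborate from 13 | OCCC[C@](C)(O)/C(C[B-](F)(F)F)=C(/C)CC[C@@H]1OC1(C)C.[K+]
F2 | step 9 | aldehyde trifluoroborate (largely as lactol) | O=CCC[C@](C)(O)/C(C[B-](F)(F)F)=C(/C)CC[C@@H]1OC1(C)C.[K+]
F3 | step 9 | cyclohexane-1,4-diol epoxide from allylation (exocyclic methylene) | C=C1[C@](C)(CC[C@@H]2OC2(C)C)[C@@H](O)CC[C@]1(C)O
F4 | step 10 | C12 pinacol boronate from hydroboration of 16 | CC1(C)OB(C[C@H]2[C@]3(C)CC[C@H](O[Si](CC)(CC)CC)C(C)(C)O[C@H]3CC[C@]2(C)O[Si](CC)(CC)CC)OC1(C)C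
F5 | step 10 | C13 pinacol boronate from Matteson homologation | CC1(C)OB(CC[C@H]2[C@]3(C)CC[C@H](O[Si](CC)(CC)CC)C(C)(C)O[C@H]3CC[C@]2(C)O[Si](CC)(CC)CC)OC1(C)C
F6 | step 15 | trans-fused 2,5,8,8-tetramethyl-4,4a,7,8-tetrahydronaphthalen-1(8aH)-one | CC1=CC[C@H]2[C@H](C1=O)C(C)(C)CC=C2C
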